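**Plan**

1. Numbering: C1 methyl-bearing ring-fusion carbon, C2/C3 cyclopentane CH2, C4 isopropyl carbinol, C5 ring-fusion CH, C6 acyloxy CH, C7=C8 (C8 methylated) alkene, C9 ketone, C10 CH2 between C9 and C1.
2. Cuts: the C6–O p-coumaroyl ester, C8–C9 (seven-membered ring), C4–isopropyl, and in one operation C1–CH3 together with C5–C6.
3. Enabling feature: C1 and C5 are the β- and α-carbons of a cyclopentanone whose carbonyl carbon is C4, so a single 3-substituted cyclopentenone takes the methyl group at C1 and, through the enolate this generates, the C6–C8 iodoenal at C5.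
4. Forward: the five-membered ring is bought; conjugate methylation–aldol joins three pieces, isopropyl is added at C4, and the seven-membered ring closes last at C8–C9 (vinyl iodide onto aldehyde), followed by oxidation, esterification and desilylation.
5. Stereochemistry: C1 from the chiral copper catalyst; C5 from aldehyde approach anti to the larger C1 arm; C6 from the chair aldol transition state of the cyclic (E)-enolate (anti, as required); C4 from addition anti to the C6 branch.

Key step: step 4

Assumption: the antipode of the chiral phosphoramidite that gives (R)-C1 on enone 5 is identified in a small trial run and used, since the sense of induction on this ester-bearing enone has to be matched empirically.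

Remark: bicyclic compounds are named on the route numbering above (not von Baeyer numbering), with descriptors on that numbering; the SMILES strings are definitive.

**Step 1**
Reactants: 1 3-ethoxycyclopent-2-en-1-one; 2 ethyl acetate
Product: 5 ethyl 2-(3-oxocyclopent-1-en-1-yl)acetate, via lithium enolate of ethyl acetate 3 (not isolated), via tertiary alcohol adduct 4 (not isolated)
Conditions: LiN(iPr)2, THF, −78 °C; then 1, −78 °C; then 1 M HCl, 0 °C to rt
Reagents that add atoms: water, O
Why: Stork–Danheiser transposition, in which the ester enolate adds 1,2 to the vinylogous ester and aqueous acid hydrolyses the enol ether and dehydrates the resulting β-hydroxy ketone to the conjugated endocyclic enone.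

**Step 2**
Reactants: 6 but-2-yn-1-ol
Product: 8 (Z)-3-iodobut-2-en-1-ol, via cyclic sodium alkenylaluminate 7 (not isolated)
Conditions: NaAlH2(OCH2CH2OMe)2, THF, 0 °C to rt; then I2, THF, −78 to 0 °C
Reagents that add atoms: iodine, II
Why: Hydroxyl-directed trans-hydroalumination of the propargylic alcohol puts aluminium on the distal alkyne carbon in a five-membered alkoxyaluminate, and iodinolysis of the C–Al bond with retention should give the Z iodide (hydroalumination–iodination).

**Step 3**
Reactants: 8 (Z)-3-iodobut-2-en-1-ol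
Product: 9 (Z)-3-iodobut-2-enal
Conditions: activated MnO2, CH2Cl2, rt, dark; used at once
Reagents that add atoms: none
Why: Allylic alcohol oxidation on MnO2 is neutral and heterogeneous, which should preserve the Z geometry of the sensitive β-iodoenal.

**Step 4**
Reactants: 5 ethyl 2-(3-oxocyclopent-1-en-1-yl)acetate; 10 trimethylaluminium; 9 (Z)-3-iodobut-2-enal
Product: 12 ethyl 2-[(1R,2S)-2-[(1R,2Z)-1-hydroxy-3-iodobut-2-en-1-yl]-1-methyl-3-oxocyclopentyl]acetate, via dimethylaluminium enolate 11 (not isolated)
Conditions: Cu(O2CC4H3S) (copper thiophene-2-carboxylate, 5 mol %), chiral biaryl phosphoramidite ligand of the N,N-bis(1-arylethyl)amine type (10 mol %), Me3Al (1.2 equiv), Et2O, −30 °C; then 9 (1.5 equiv), −78 °C; aq. KNaC4H4O6 (potassium sodium tartrate)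
Reagents that add atoms: trimethylaluminium (compound 10), C[Al](C)C
Why: Methyl transfer from Me3Al to the ligand-bound monovalent copper centre gives a chiral methylcopper species that adds to C1 of the aluminium-activated enone and leaves dimethylaluminium enolate 11 with its double bond fixed between C4 and C5, and this enolate then adds 1,2 to aldehyde 9 through a closed six-membered aluminium-bridged transition state. The closest known reaction type is the copper-catalysed enantioselective conjugate addition of trialkylaluminium reagents to β-substituted cyclic enones with aldol trapping of the aluminium enolate. No ring is closed. C1 is set by the chiral ligand, C5 by approach of the aldehyde anti to the larger CH2CO2Et arm on the neighbouring quaternary carbon (so the new branch is cis to the methyl group, as the trans ring fusion needs), and C6 by the chair transition state of the necessarily (E)-configured cyclic enolate, which leads to the anti aldol that matches the target. The step needs 1,4- over 1,2-methyl transfer, reaction at C5 and not C3, and 1,2-attack on the enal; the first is secured by the copper catalyst, the second because the enolate is born at C5 and is not equilibrated before the aldehyde arrives, and the third by the hard, chelating aluminium enolate at −78 °C.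

**Step 5**
Reactants: 12 aldol adduct
Product: 13 ethyl 2-[(1R,2S)-2-[(1R,2Z)-1-(tert-butyldimethylsilyloxy)-3-iodobut-2-en-1-yl]-1-methyl-3-oxocyclopentyl]acetate
Conditions: tBuMe2SiOTf (1.1 equiv), 2,6-lutidine, CH2Cl2, −78 °C
Reagents that add atoms: tert-butyldimethylsilyl trifluoromethanesulfonate, CC(C)(C)[Si](C)(C)OS(=O)(=O)C(F)(F)F
Why: Silyl triflate with a hindered pyridine base silylates the secondary alcohol at low temperature (silyl ether protection), which should avoid retro-aldol cleavage, β-elimination and epimerisation at C5.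

**Step 6**
Reactants: 13 silyl ether ketone
Product: 14 ethyl 2-[(1R,2S,3R)-2-[(1R,2Z)-1-(tert-butyldimethylsilyloxy)-3-iodobut-2-en-1-yl]-3-hydroxy-1-methyl-3-(propan-2-yl)cyclopentyl]acetate
Conditions: iPrMgCl, anhydrous CeCl3, THF, −78 °C
Reagents that add atoms: isopropylmagnesium chloride, CC(C)[Mg]Cl
Why: The organocerium reagent (Imamoto addition) should add to the hindered, enolisable C4 ketone without reduction, enolisation or attack on the ester, from the face anti to the adjacent C6 branch and the C1 methyl group, so that the new hydroxyl is cis to the C6 branch (4R).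

**Step 7**
Reactants: 14 tertiary alcohol ester
Product: 15 (1R,2S,3R)-2-[(1R,2Z)-1-(tert-butyldimethylsilyloxy)-3-iodobut-2-en-1-yl]-3-(2-hydroxyethyl)-3-methyl-1-(propan-2-yl)cyclopentan-1-ol
Conditions: iBu2AlH (4 equiv), CH2Cl2, −78 to 0 °C; aq. KNaC4H4O6
Reagents that add atoms: none
Why: Excess iBu2AlH reduces the ethyl ester to the primary alcohol (ester reduction), while the tertiary alkoxide, silyl ether and vinyl iodide are inert at or below 0 °C.

**Step 8**
Reactants: 15 diol
Product: 16 2-[(1R,2S,3R)-2-[(1R,2Z)-1-(tert-butyldimethylsilyloxy)-3-iodobut-2-en-1-yl]-3-hydroxy-1-methyl-3-(propan-2-yl)cyclopentyl]acetaldehyde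
Conditions: Dess–Martin periodinane, CH2Cl2, 0 °C to rt
Reagents that add atoms: none
Why: Dess–Martin oxidation takes the primary alcohol to the aldehyde without over-oxidation; the tertiary alcohol cannot be oxidised and, being trans to the C10 arm, cannot form a lactol.

**Step 9**
Reactants: 16 iodo aldehyde
Product: 17 trans-fused hydroazulene 4,9-diol 6-silyl ether (C9 epimers)
Conditions: CrCl2 (8 equiv), NiCl2 (2 mol %), degassed DMSO, rt, 0.005 M
Reagents that add atoms: none
Why: Nozaki–Hiyama–Kishi reaction, in which zerovalent nickel inserts into the C8–I bond, transmetalation gives an alkenyl trivalent chromium species, and this adds to the C9 aldehyde within the molecule with retention of the Z geometry and tolerance of the free tertiary alcohol; the C9 epimer mixture is removed by the next step.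

**Step 10**
Reactants: 17 allylic alcohol
Product: 18 hydroazulene enone 6-silyl ether
Conditions: Dess–Martin periodinane, CH2Cl2, rt
Reagents that add atoms: none
Why: Dess–Martin oxidation of the secondary allylic alcohol should give the same conjugated enone from both C9 epimers and leave the tertiary alcohol and silyl ether untouched.

**Step 11**
Reactants: 18 enone silyl ether
Product: 19 (1R,4R,5S,6S)-4,6-dihydroxy enone
Conditions: HF·pyridine, THF/pyridine, 0 °C to rt
Reagents that add atoms: none
Why: Fluoride cleavage of the Si–O bond under mildly acidic conditions (desilylation) frees the C6 hydroxyl while avoiding base-induced isomerisation of the γ-hydroxy enone and dehydration of the tertiary alcohol.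

**Step 12**
Reactants: 20 p-coumaric acid
Product: 22 (E)-3-[4-(tert-butyldimethylsilyloxy)phenyl]prop-2-enoic acid, via bis-silylated coumarate 21 (not isolated)
Conditions: tBuMe2SiCl (2.2 equiv), imidazole, DMF, rt; then AcOH/THF/H2O, rt
Reagents that add atoms: tert-butyldimethylsilyl chloride, CC(C)(C)[Si](C)(C)Cl
Why: Silyl chloride and imidazole silylate both the phenol and the acid (silyl protection), and the far more labile silyl ester is then hydrolysed selectively by dilute aqueous acetic acid.

**Step 13**
Reactants: 19 diol enone; 22 silyl-protected coumaric acid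
Product: 24 6-O-[(E)-4-(tert-butyldimethylsilyloxy)cinnamoyl] ester of 19, via mixed trichlorobenzoic anhydride 23 (not isolated)
Conditions: 22, 2,4,6-trichlorobenzoyl chloride, Et3N, THF, rt; then 19, DMAP, toluene, rt
Reagents that add atoms: none
Why: Yamaguchi esterification, in which DMAP attacks the mixed anhydride at the unhindered cinnamoyl carbonyl and the acylpyridinium acylates the secondary C6 hydroxyl with retention, the tertiary C4 hydroxyl being too hindered to react.

**Step 14**
Reactants: 24 silyl-protected ester
Product: 25 CNP0310968.1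
Conditions: Bu4NF, AcOH, THF, 0 °C
Reagents that add atoms: none
Why: Buffered fluoride should remove the aryl silyl ether rapidly at 0 °C (desilylation) under conditions that leave the cinnamate ester, enone and tertiary alcohol intact.

**Compound list**

1 | 3-ethoxycyclopent-2-en-1-one | CCOC1=CC(=O)CC1 | starting material
2 | ethyl acetate | CCOC(C)=O | starting material
3 | lithium enolate of ethyl acetate | C=C(O[Li])OCC | intermediate (not isolated)
4 | ethyl 2-(3-ethoxy-1-hydroxycyclopent-2-en-1-yl)acetate (racemic) | CCOC(=O)CC1(O)C=C(OCC)CC1 | intermediate (not isolated)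
5 | ethyl 2-(3-oxocyclopent-1-en-1-yl)acetate | CCOC(=O)CC1=CC(=O)CC1 | intermediate
6 | but-2-yn-1-ol | CC#CCO | starting material
7 | cyclic sodium bis(2-methoxyethoxy)alkenylaluminate of but-2-yn-1-ol (Al on C3, O–Al bond) | CC1=CCO[Al-]1(OCCOC)OCCOC.[Na+] | intermediate (not isolated)
8 | (Z)-3-iodobut-2-en-1-ol | C/C(I)=C/CO | intermediate
9 | (Z)-3-iodobut-2-enal | C/C(I)=C/C=O | intermediate
10 | trimethylaluminium | C[Al](C)C | starting material
11 | dimethylaluminium enolate of ethyl 2-(1-methyl-3-oxocyclopentyl)acetate (C4=C5 enolate, C1 R) | CCOC(=O)C[C@@]1(C)CCC(O[Al](C)C)=C1 | intermediate (not isolated)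
12 | ethyl 2-[(1R,2S)-2-[(1R,2Z)-1-hydroxy-3-iodobut-2-en-1-yl]-1-methyl-3-oxocyclopentyl]acetate | C/C(I)=C/[C@H](O)[C@@H]1[C@](C)(CCC1=O)CC(=O)OCC | intermediate
13 | ethyl 2-[(1R,2S)-2-[(1R,2Z)-1-(tert-butyldimethylsilyloxy)-3-iodobut-2-en-1-yl]-1-methyl-3-oxocyclopentyl]acetate | C/C(I)=C/[C@H](O[Si](C)(C)C(C)(C)C)[C@@H]1[C@](C)(CCC1=O)CC(=O)OCC | intermediate
14 | ethyl 2-[(1R,2S,3R)-2-[(1R,2Z)-1-(tert-butyldimethylsilyloxy)-3-iodobut-2-en-1-yl]-3-hydroxy-1-methyl-3-(propan-2-yl)cyclopentyl]acetate | C/C(I)=C/[C@H](O[Si](C)(C)C(C)(C)C)[C@@H]1[C@](C)(CC[C@@]1(O)C(C)C)CC(=O)OCC | intermediate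
15 | (1R,2S,3R)-2-[(1R,2Z)-1-(tert-butyldimethylsilyloxy)-3-iodobut-2-en-1-yl]-3-(2-hydroxyethyl)-3-methyl-1-(propan-2-yl)cyclopentan-1-ol | C/C(I)=C/[C@H](O[Si](C)(C)C(C)(C)C)[C@@H]1[C@](C)(CC[C@@]1(O)C(C)C)CCO | intermediate
16 | 2-[(1R,2S,3R)-2-[(1R,2Z)-1-(tert-butyldimethylsilyloxy)-3-iodobut-2-en-1-yl]-3-hydroxy-1-methyl-3-(propan-2-yl)cyclopentyl]acetaldehyde | C/C(I)=C/[C@H](O[Si](C)(C)C(C)(C)C)[C@@H]1[C@](C)(CC[C@@]1(O)C(C)C)CC=O | intermediate
17 | (1R,4R,5S,6S)-6-(tert-butyldimethylsilyloxy)-4-isopropyl-1,8-dimethyl-trans-bicyclo[5.3.0]dec-7-ene-4,9-diol (route numbering; both C9 epimers) | CC1=C[C@H](O[Si](C)(C)C(C)(C)C)[C@@H]2[C@](C)(CC[C@@]2(O)C(C)C)CC1O | intermediate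
18 | (1R,4R,5S,6S)-6-(tert-butyldimethylsilyloxy)-4-hydroxy-4-isopropyl-1,8-dimethyl-trans-bicyclo[5.3.0]dec-7-en-9-one (route numbering) | CC1=C[C@H](O[Si](C)(C)C(C)(C)C)[C@@H]2[C@](C)(CC[C@@]2(O)C(C)C)CC1=O | intermediate
19 | (1R,4R,5S,6S)-4,6-dihydroxy-4-isopropyl-1,8-dimethyl-trans-bicyclo[5.3.0]dec-7-en-9-one (route numbering) | CC1=C[C@H](O)[C@@H]2[C@](C)(CC[C@@]2(O)C(C)C)CC1=O | intermediate
20 | p-coumaric acid, (E)-3-(4-hydroxyphenyl)prop-2-enoic acid | OC(=O)/C=C/c1ccc(O)cc1 | starting material
21 | tert-butyldimethylsilyl (E)-3-[4-(tert-butyldimethylsilyloxy)phenyl]prop-2-enoate | CC(C)(C)[Si](C)(C)OC(=O)/C=C/c1ccc(O[Si](C)(C)C(C)(C)C)cc1 | intermediate (not isolated)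
22 | (E)-3-[4-(tert-butyldimethylsilyloxy)phenyl]prop-2-enoic acid | OC(=O)/C=C/c1ccc(O[Si](C)(C)C(C)(C)C)cc1 | intermediate
23 | (E)-3-[4-(tert-butyldimethylsilyloxy)phenyl]prop-2-enoic 2,4,6-trichlorobenzoic anhydride | CC(C)(C)[Si](C)(C)Oc1ccc(/C=C/C(=O)OC(=O)c2c(Cl)cc(Cl)cc2Cl)cc1 | intermediate (not isolated)
24 | 6-O-[(E)-3-[4-(tert-butyldimethylsilyloxy)phenyl]prop-2-enoyl] ester of 19, (1R,4R,5S,6S) | CC1=C[C@H](OC(=O)/C=C/c2ccc(O[Si](C)(C)C(C)(C)C)cc2)[C@@H]2[C@](C)(CC[C@@]2(O)C(C)C)CC1=O | intermediate
25 | CNP0310968.1, 6-O-[(E)-3-(4-hydroxyphenyl)prop-2-enoyl] ester of 19, (1R,4R,5S,6S) | CC1=C[C@H](OC(=O)/C=C/c2ccc(O)cc2)[C@@H]2[C@](C)(CC[C@@]2(O)C(C)C)CC1=O | target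

**Step count**

Total: 14 steps. Longest linear sequence: 12 steps (6 to 25 through steps 2–11, 13 and 14).

**Steps most likely to fail**

Step 4. The aluminium enolate may capture the aldehyde slowly, so that methyl transfer from residual Me3Al to the enal or proton exchange at the acidic CH2 of the ester arm competes, and facial or C6 selectivity may erode. Fallback: setting out from 5, the same copper-catalysed methyl addition is run but enolate 11 is intercepted with Me3SiOTf, giving the regio-defined silyl enol ether ethyl 2-[(1R)-1-methyl-3-(trimethylsilyloxy)cyclopent-2-en-1-yl]acetate F1, which is isolated. F1 is then combined with 9 in a BF3·OEt2-promoted Mukaiyama aldol addition (CH2Cl2, −78 °C), which separates the two bond formations and comes back to the route at 12; the diastereomers at C5 and C6 would be separated by chromatography at that point.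

Step 6. Enolisation of the hindered C4 ketone toward C5 with loss of silanolate, or β-hydride reduction, may outrun isopropyl transfer. Fallback: setting out from 13, the smaller sp2 nucleophile CH2=C(CH3)MgBr with CeCl3 (THF, −78 °C), which cannot deliver a β-hydride, is added to give the isopropenyl carbinol ethyl 2-[(1R,2S,3S)-2-[(1R,2Z)-1-(tert-butyldimethylsilyloxy)-3-iodobut-2-en-1-yl]-3-hydroxy-1-methyl-3-(prop-1-en-2-yl)cyclopentyl]acetate F2 (same spatial arrangement; the descriptor changes with the priority order). Its 1,1-disubstituted alkene is then saturated with diimide (2-nitrobenzenesulfonyl hydrazide, Et3N, CH2Cl2, rt), which spares the trisubstituted vinyl iodide, and the route is rejoined at 14.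

Step 9. Intermolecular coupling, or protonation of the alkenylchromium species before it reaches the aldehyde, may compete with closure of the trans-fused seven-membered ring. Fallback: setting out from 14, the ester is converted into the Weinreb amide 2-[(1R,2S,3R)-2-[(1R,2Z)-1-(tert-butyldimethylsilyloxy)-3-iodobut-2-en-1-yl]-3-hydroxy-1-methyl-3-(propan-2-yl)cyclopentyl]-N-methoxy-N-methylacetamide F3 (MeNHOMe·HCl, Me3Al, CH2Cl2, 0 °C to rt). Iodine–lithium exchange with tBuLi (THF, −78 °C, one extra equivalent for the tertiary hydroxyl) then lets the C8 alkenyllithium acylate the amide within the molecule, giving enone 18 directly and bypassing 15, 16 and 17.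

**Further compounds**

F1 | step 4 | ethyl 2-[(1R)-1-methyl-3-(trimethylsilyloxy)cyclopent-2-en-1-yl]acetate | CCOC(=O)C[C@@]1(C)CCC(O[Si](C)(C)C)=C1
F2 | step 6 | ethyl 2-[(1R,2S,3S)-2-[(1R,2Z)-1-(tert-butyldimethylsilyloxy)-3-iodobut-2-en-1-yl]-3-hydroxy-1-methyl-3-(prop-1-en-2-yl)cyclopentyl]acetate | C/C(I)=C/[C@H](O[Si](C)(C)C(C)(C)C)[C@@H]1[C@](C)(CC[C@@]1(O)C(C)=C)CC(=O)OCC
F3 | step 9 | 2-[(1R,2S,3R)-2-[(1R,2Z)-1-(tert-butyldimethylsilyloxy)-3-iodobut-2-en-1-yl]-3-hydroxy-1-methyl-3-(propan-2-yl)cyclopentyl]-N-methoxy-N-methylacetamide | C/C(I)=C/[C@H](O[Si](C)(C)C(C)(C)C)[C@@H]1[C@](C)(CC[C@@]1(O)C(C)C)CC(=O)N(C)OC
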